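The cyclohexane ring is numbered as in iridal (C6–C11): the acyloxypropyl arm sits on C6, the enal on C7, a methyl on C10, and C11 is quaternary. The ring is cut at C7–C8 and C10–C11. C8–C9–C10(CH3) corresponds to crotonaldehyde, a 1,3-bis-electrophile, and C11–C6–C7 can serve as a graded 1,3-bis-nucleophile. The precursor is a carvone-derived silyl enol ether (C11) carrying a propynyl group (C7, C2, C25) on C6; the carvone ring ties C12 to C3. In one pot, an iminium-catalysed Mukaiyama–Michael addition forms C10–C11 with both stereocentres. Alkyne–carbonyl metathesis then forms C7–C8 and moves the aldehyde oxygen to C2. Later cleavage of C12–C3 frees both side arms.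

Key step: step 2

Remark: C1 = CHO, C2 = its α-carbon (methyl C25), C3–C5 = propyl arm (C3 bears O), and C12–C24 = long chain counted from the ring. Commercial crotonaldehyde is taken as the E isomer.

Step 1
Reactants: 1 (S)-(+)-carvone; 2 1-propynylmagnesium bromide
Product: 3 TBS enol ether of (3R,5S)-2-methyl-5-isopropenyl-3-(prop-1-ynyl)cyclohexanone (enol double bond C11=C12; propynyl trans to isopropenyl)
Conditions: 2, ZnBr2, THF, 0 °C; then 1, TBSOTf, Et2O–THF, −40 °C
Reagents that add atoms: 1-propynylmagnesium bromide (2) CC#C[Mg]Br; tert-butyldimethylsilyl triflate CC(C)(C)[Si](C)(C)OS(=O)(=O)C(F)(F)F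
Why: In this silyl-triflate-promoted conjugate addition of an alkynylzinc halide, O-silylation gives a silyloxyallyl cation that is attacked axially at C6, anti to the equatorial isopropenyl group, and the enol ether is fixed regiospecifically at C11.

Step 2
Reactants: 3 TBS enol ether; 4 (E)-crotonaldehyde
Product: 6 (3S,4aR,8R,8aR)-5-acetyl-8,8a-dimethyl-3-isopropenyl-3,4,4a,7,8,8a-hexahydronaphthalen-1(2H)-one (trans-fused), via keto aldehyde 5 (not isolated)
Conditions: (2S,5S)-5-benzyl-2-tert-butyl-3-methylimidazolidin-4-one·CF3CO2H (20 mol %), 4 (3 equiv), H2O (2 equiv), CH2Cl2, −20 °C; then 4 Å MS, BF3·OEt2 (3 equiv), −20 → 0 °C, same flask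
Reagents that add atoms: (E)-crotonaldehyde (4) C/C=C/C=O
Why: The imidazolidinone condenses with 4 to an E-iminium ion whose β-carbon (C10) is attacked by the enol silane carbon C11 of 3 (organocatalytic Mukaiyama–Michael addition; water takes up the silyl group and releases the catalyst), giving keto aldehyde 5. BF3 then activates the new aldehyde carbon C8, the proximal alkyne carbon C7 attacks it in a 6-exo-dig closure, and the vinyl cation at C2 collapses through an oxetene whose opening gives the C7=C8 enone with the former aldehyde oxygen on C2 (ring-closing alkyne–carbonyl metathesis of a 6-alkynal). C11 is set by the substrate, because the propynyl group on C6 sits pseudoaxial to avoid A(1,2) strain and the electrophile enters axially on the opposite face, which makes the new ring trans-fused. C10 is set by the catalyst, whose benzyl group leaves one face of the iminium ion open, in the sense established for carbon nucleophiles and crotonaldehyde (R). The step needs three selectivities: 1,4- over 1,2-addition (secured by iminium activation), C11 reacting before C7 (enol silane against unactivated alkyne), and closure at C7 rather than an aldol at C3 or C9 (only C7 of the alkyne can close a six-membered ring, and that closure is irreversible, whereas the aldols are reversible).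

Step 3
Reactants: 6 trans-decalin enedione
Product: 8 (Z)-1-[(4R,4aR,7S,8aR)-4,4a-dimethyl-5-oxo-7-isopropenyl-octahydronaphthalen-1(2H)-ylidene]ethyl triflate (OTf syn to C6), via lithium enolate 7 (not isolated)
Conditions: LiB(s-Bu)3H (1.05 equiv), THF, −78 °C; then N-(5-chloro-2-pyridyl)bis(trifluoromethanesulfonimide), −78 → 0 °C
Reagents that add atoms: N-(5-chloro-2-pyridyl)bis(trifluoromethanesulfonimide) Clc1ccc(nc1)N(S(=O)(=O)C(F)(F)F)S(=O)(=O)C(F)(F)F
Why: In this conjugate reduction–triflation, hydride adds to C8 of the s-trans enone (oxygen, not methyl, turned toward substituted C6), so the enolate oxygen ends syn to C6 and is trapped with retention, while the neopentyl C12 ketone should react more slowly with the bulky hydride.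

Step 4
Reactants: 8 Z-enol triflate
Product: 9 (2Z)-2-[(4R,4aR,7S,8aR)-4,4a-dimethyl-5-oxo-7-isopropenyl-octahydronaphthalen-1(2H)-ylidene]-N-methoxy-N-methylpropanamide
Conditions: Pd(OAc)2 (10 mol %), dppp, CO (1 atm), MeNH(OMe)·HCl, Et3N, DMF, 60 °C
Reagents that add atoms: carbon monoxide [C-]#[O+]; N,O-dimethylhydroxylamine hydrochloride CNOC.Cl
Why: Palladium-catalysed aminocarbonylation of an alkenyl triflate proceeds with retention of alkene geometry, so C1 is placed syn to C6 as in the target.

Step 5
Reactants: 9 N-methoxy-N-methylamide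
Product: 11 (2Z)-2-[(4R,4aR,8aR)-4,4a-dimethyl-5-oxo-octahydronaphthalen-1(2H)-ylidene]-N-methoxy-N-methylpropanamide, via methoxy hydroperoxide 10 (not isolated)
Conditions: O3, MeOH, −78 °C; then PhSH, FeSO4·7H2O, −78 °C → rt
Reagents that add atoms: none
Why: In this hydrodealkenylation, ozonolysis of the electron-rich isopropenyl group in methanol gives an α-methoxy hydroperoxide, Fe(II) converts it to an alkoxy radical, β-scission expels methyl acetate, and the ring radical takes H from the thiol; the electron-poor tetrasubstituted alkene and all remaining stereocentres are untouched.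

Step 6
Reactants: 11 keto amide
Product: 13 C12 enol triflate of 11 (C12=C3), via potassium enolate 12 (not isolated)
Conditions: KHMDS, THF, −78 °C; then PhNTf2, −78 → 0 °C
Reagents that add atoms: N-phenylbis(trifluoromethanesulfonimide) O=S(=O)(N(c1ccccc1)S(=O)(=O)C(F)(F)F)C(F)(F)F
Why: Kinetic enolisation and O-triflation are regiospecific because only C3 carries α-hydrogens next to the C12 ketone (C11 is quaternary).

Step 7
Reactants: 13 enol triflate
Product: 14 cyclohexene (C12H=C3H in place of the ketone; other centres as in 11)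
Conditions: Pd(OAc)2 (5 mol %), PPh3, HCO2H, n-Bu3N, DMF, 60 °C
Reagents that add atoms: none
Why: Palladium-catalysed formate reduction of an alkenyl triflate replaces OTf by H without affecting the amide or the tetrasubstituted alkene.

Step 8
Reactants: 14 cyclohexene
Product: 16 (2Z)-2-[(2R,3R,4R)-3-formyl-3,4-dimethyl-2-(3-oxopropyl)cyclohexylidene]-N-methoxy-N-methylpropanamide, via cis-diol 15 (not isolated)
Conditions: OsO4 (2 mol %), NaIO4, 2,6-lutidine, dioxane–H2O, rt
Reagents that add atoms: osmium tetroxide (catalytic oxygen carrier) O=[Os](=O)(=O)=O; sodium periodate (terminal oxidant) [Na+].[O-]I(=O)(=O)=O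
Why: In this Lemieux–Johnson cleavage, osmylation selects the accessible cis-disubstituted alkene over the hindered, electron-poor tetrasubstituted one, and periodate cuts C12–C3, opening the former carvone ring to the two arms.

Step 9
Reactants: 16 dialdehyde
Product: 17 hydroxy aldehyde (C3 CH2OH, C12 CHO; C6, C10, C11 as in 16)
Conditions: LiAlH(O-t-Bu)3 (1.0 equiv), THF, −78 °C
Reagents that add atoms: none
Why: In this chemoselective hydride reduction, the bulky reagent should reduce the unhindered C3 aldehyde well before the neopentyl C12 aldehyde or the amide.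

Step 10
Reactants: 17 hydroxy aldehyde; 18 decanoyl chloride
Product: 19 C3 decanoate aldehyde
Conditions: 18, pyridine, DMAP (cat.), CH2Cl2, 0 °C
Reagents that add atoms: decanoyl chloride (18) CCCCCCCCCC(=O)Cl
Why: DMAP-catalysed O-acylation of the only hydroxyl group installs the ester of the target.

Step 11
Reactants: 19 decanoate aldehyde; 20 methyltriphenylphosphonium bromide
Product: 21 C11 vinyl compound (C12H=C13H2)
Conditions: 20, KHMDS, THF, 0 °C; then 19, −78 → 0 °C
Reagents that add atoms: methyltriphenylphosphonium bromide (20) C[P+](c1ccccc1)(c1ccccc1)c1ccccc1.[Br-]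
Why: Wittig methylenation of a non-enolisable aldehyde is faster than attack of the ylide on the ester or amide and cannot epimerise C11.

Step 12
Reactants: 22 propargyl alcohol
Product: 24 (E)-3-iodo-2-methylprop-2-en-1-ol, via alkenylalane 23 (not isolated)
Conditions: Me3Al (3 equiv), Cp2ZrCl2 (25 mol %), CH2Cl2, 0 °C → rt; then I2, THF, −30 °C
Reagents that add atoms: trimethylaluminium C[Al](C)C; iodine II
Why: Zirconium-catalysed carboalumination adds methyl and aluminium syn, with methyl at the internal carbon, and iodinolysis proceeds with retention, which fixes the E geometry of C14=C15.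

Step 13
Reactants: 24 iodo allylic alcohol
Product: 25 (E)-3-iodo-2-methylprop-2-enal
Conditions: MnO2, CH2Cl2, rt
Reagents that add atoms: none
Why: Manganese dioxide oxidation of a primary allylic alcohol stops at the enal and leaves the alkenyl iodide and its geometry intact.

Step 14
Reactants: 25 iodo enal; 26 geranyl chloride
Product: 27 racemic (1E,5E)-1-iodo-2,6,10-trimethylundeca-1,5,9-trien-3-ol
Conditions: BaI2, lithium biphenylide (2 equiv), THF, rt; 26, −78 °C; then 25, −78 °C
Reagents that add atoms: geranyl chloride (26) ClC/C=C(\C)CCC=C(C)C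
Why: Allylbarium reagents add 1,2 to enals through their α-carbon with retention of the E alkene, which gives the linear C16–C17 connection instead of the branched adduct.

Step 15
Reactants: 27 racemic alcohol
Product: 28 (1E,5E)-1-iodo-2,6,10-trimethylundeca-1,5,9-trien-3-one
Conditions: DMP, NaHCO3, CH2Cl2, 0 °C
Reagents that add atoms: none
Why: Buffered periodinane oxidation is mild enough to avoid migration of the β,γ-double bond into conjugation.

Step 16
Reactants: 28 iodo enone
Product: 30 (3R,1E,5E)-1-iodo-2,6,10-trimethylundeca-1,5,9-trien-3-ol, via catechol borate 29 (not isolated)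
Conditions: (S)-Me-CBS oxazaborolidine (20 mol %), catecholborane, toluene, −78 °C; aqueous work-up
Reagents that add atoms: none
Why: In this CBS reduction, the α-branched iodoalkenyl group acts as the large substituent and CH2 as the small one, so the (S)-catalyst should deliver hydride to give the (R)-carbinol C16, and catecholborane at low temperature spares the alkenes.

Step 17
Reactants: 21 vinyl compound; 30 (R)-alkenyl iodide
Product: 32 fully assembled N-methoxy-N-methylamide (target with C(=O)N(Me)OMe at C1), via B-alkyl-9-BBN 31 (not isolated)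
Conditions: 9-BBN, THF, rt; then 30, Pd(dppf)Cl2 (5 mol %), AsPh3, Cs2CO3, DMF–H2O, rt
Reagents that add atoms: alkenyl iodide (30) I/C=C(\C)[C@H](O)C/C=C(\C)CCC=C(C)C
Why: In this hydroboration and B-alkyl Suzuki–Miyaura coupling, 9-BBN adds only to the monosubstituted alkene, placing boron on C13, and the coupling forms C13–C14 with retention of the E-iodide geometry in the presence of the free C16 hydroxyl.

Step 18
Reactants: 32 assembled amide
Product: 34 target CNP0270550.1 (2Z,6S,10R,11R,14E,16R,18E), via zirconium hemiaminal 33 (not isolated)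
Conditions: Cp2Zr(H)Cl (3 equiv), THF, rt; then H2O/silica gel
Reagents that add atoms: none
Why: Hydrozirconation of the tertiary amide carbonyl gives a stable O-zirconated hemiaminal that releases the enal only on hydrolysis, a reduction known to leave alkyl esters alone and to be much faster than hydrozirconation of trisubstituted alkenes.

Compound list
1 | (S)-(+)-carvone | CC1=CC[C@@H](CC1=O)C(C)=C | starting material
2 | 1-propynylmagnesium bromide | CC#C[Mg]Br | starting material
3 | tert-butyl(dimethyl){[(3R,5S)-2-methyl-5-(prop-1-en-2-yl)-3-(prop-1-yn-1-yl)cyclohex-1-en-1-yl]oxy}silane | C1[C@@H](C(C)=C)C[C@H](C#CC)C(C)=C1O[Si](C)(C)C(C)(C)C | intermediate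
4 | (E)-crotonaldehyde | C/C=C/C=O | starting material
5 | (3R)-3-[(1R,4S,6R)-1-methyl-2-oxo-4-(prop-1-en-2-yl)-6-(prop-1-yn-1-yl)cyclohexyl]butanal | C1[C@@H](C(C)=C)C[C@H](C#CC)[C@@](C)([C@H](C)CC=O)C1=O | intermediate
6 | (3S,4aR,8R,8aR)-5-acetyl-8,8a-dimethyl-3-(prop-1-en-2-yl)-3,4,4a,7,8,8a-hexahydronaphthalen-1(2H)-one | C1[C@@H](C(C)=C)C[C@@H]2C(C(C)=O)=CC[C@@H](C)[C@@]2(C)C1=O | intermediate
7 | lithium (Z)-enolate from 1,4-reduction of 6 (O syn to C6) | C1[C@@H](C(C)=C)C[C@@H]2/C(=C(/C)[O-])CC[C@@H](C)[C@@]2(C)C1=O.[Li+] | intermediate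
8 | (Z)-1-[(4R,4aR,7S,8aR)-4,4a-dimethyl-5-oxo-7-(prop-1-en-2-yl)octahydronaphthalen-1(2H)-ylidene]ethyl trifluoromethanesulfonate | C1[C@@H](C(C)=C)C[C@@H]2/C(=C(/C)OS(=O)(=O)C(F)(F)F)CC[C@@H](C)[C@@]2(C)C1=O | intermediate
9 | (2Z)-2-[(4R,4aR,7S,8aR)-4,4a-dimethyl-5-oxo-7-(prop-1-en-2-yl)octahydronaphthalen-1(2H)-ylidene]-N-methoxy-N-methylpropanamide | C1[C@@H](C(C)=C)C[C@@H]2/C(=C(/C)C(=O)N(C)OC)CC[C@@H](C)[C@@]2(C)C1=O | intermediate
10 | α-methoxy hydroperoxide from 9 (2-hydroperoxy-2-methoxypropan-2-yl in place of isopropenyl; epimers at that carbon) | C1[C@@H](C(C)(OC)OO)C[C@@H]2/C(=C(/C)C(=O)N(C)OC)CC[C@@H](C)[C@@]2(C)C1=O | intermediate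
11 | (2Z)-2-[(4R,4aR,8aR)-4,4a-dimethyl-5-oxo-octahydronaphthalen-1(2H)-ylidene]-N-methoxy-N-methylpropanamide | C1CC[C@@H]2/C(=C(/C)C(=O)N(C)OC)CC[C@@H](C)[C@@]2(C)C1=O | intermediate
12 | potassium C12=C3 enolate of 11 | [K+].[O-]C1=CCC[C@@H]2/C(=C(/C)C(=O)N(C)OC)CC[C@@H](C)[C@@]12C | intermediate
13 | C12 enol triflate of 11 (C12=C3) | FC(F)(F)S(=O)(=O)OC1=CCC[C@@H]2/C(=C(/C)C(=O)N(C)OC)CC[C@@H](C)[C@@]12C | intermediate
14 | cyclohexene with C12H=C3H (other centres as in 11) | C1=CCC[C@@H]2/C(=C(/C)C(=O)N(C)OC)CC[C@@H](C)[C@@]12C | intermediate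
15 | C12,C3 cis-diol of 14 (face not specified) | OC1C(O)CC[C@@H]2/C(=C(/C)C(=O)N(C)OC)CC[C@@H](C)[C@@]12C | intermediate
16 | (2Z)-2-[(2R,3R,4R)-3-formyl-3,4-dimethyl-2-(3-oxopropyl)cyclohexylidene]-N-methoxy-N-methylpropanamide | O=CCC[C@@H]1/C(=C(/C)C(=O)N(C)OC)CC[C@@H](C)[C@@]1(C)C=O | intermediate
17 | C3 alcohol, C12 aldehyde (3-hydroxypropyl analogue of 16) | OCCC[C@@H]1/C(=C(/C)C(=O)N(C)OC)CC[C@@H](C)[C@@]1(C)C=O | intermediate
18 | decanoyl chloride | CCCCCCCCCC(=O)Cl | starting material
19 | C3 decanoate of 17 | CCCCCCCCCC(=O)OCCC[C@@H]1/C(=C(/C)C(=O)N(C)OC)CC[C@@H](C)[C@@]1(C)C=O | intermediate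
20 | methyltriphenylphosphonium bromide | C[P+](c1ccccc1)(c1ccccc1)c1ccccc1.[Br-] | starting material
21 | C11 vinyl compound (CH=CH2 in place of CHO of 19) | CCCCCCCCCC(=O)OCCC[C@@H]1/C(=C(/C)C(=O)N(C)OC)CC[C@@H](C)[C@@]1(C)C=C | intermediate
22 | propargyl alcohol | C#CCO | starting material
23 | (E)-alkenylalane, O-aluminated (Al cis to methyl) | C[Al](C)/C=C(\C)CO[Al](C)C | intermediate
24 | (E)-3-iodo-2-methylprop-2-en-1-ol | OC/C(C)=C/I | intermediate
25 | (E)-3-iodo-2-methylprop-2-enal | O=C/C(C)=C/I | intermediate
26 | geranyl chloride | ClC/C=C(\C)CCC=C(C)C | starting material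
27 | racemic (1E,5E)-1-iodo-2,6,10-trimethylundeca-1,5,9-trien-3-ol | I/C=C(\C)C(O)C/C=C(\C)CCC=C(C)C | intermediate
28 | (1E,5E)-1-iodo-2,6,10-trimethylundeca-1,5,9-trien-3-one | I/C=C(\C)C(=O)C/C=C(\C)CCC=C(C)C | intermediate
29 | catechol borate of 30 | I/C=C(\C)[C@H](OB1Oc2ccccc2O1)C/C=C(\C)CCC=C(C)C | intermediate
30 | (3R,1E,5E)-1-iodo-2,6,10-trimethylundeca-1,5,9-trien-3-ol | I/C=C(\C)[C@H](O)C/C=C(\C)CCC=C(C)C | intermediate
31 | B-alkyl-9-BBN from 21 (boron on C13) | CCCCCCCCCC(=O)OCCC[C@@H]1/C(=C(/C)C(=O)N(C)OC)CC[C@@H](C)[C@@]1(C)CCB1C2CCCC1CCC2 | intermediate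
32 | target skeleton with N-methoxy-N-methylamide at C1 | CCCCCCCCCC(=O)OCCC[C@@H]1/C(=C(/C)C(=O)N(C)OC)CC[C@@H](C)[C@@]1(C)CC/C=C(\C)[C@H](O)C/C=C(\C)CCC=C(C)C | intermediate
33 | O-zirconated hemiaminal at C1, C16 zirconium alkoxide (Cp drawn η1) | CCCCCCCCCC(=O)OCCC[C@@H]1/C(=C(/C)C(O[Zr](Cl)(C2C=CC=C2)C2C=CC=C2)N(C)OC)CC[C@@H](C)[C@@]1(C)CC/C=C(\C)[C@H](O[Zr](Cl)(C2C=CC=C2)C2C=CC=C2)C/C=C(\C)CCC=C(C)C | intermediate
34 | CNP0270550.1 (2Z,6S,10R,11R,14E,16R,18E) | CCCCCCCCCC(=O)OCCC[C@@H]1/C(=C(/C)C=O)CC[C@@H](C)[C@@]1(C)CC/C=C(\C)[C@H](O)C/C=C(\C)CCC=C(C)C | target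

Total step count: 18. Longest linear sequence: 13 steps (steps 1–11, 17, 18).

Steps most likely to fail

Step 2. Several processes could defeat it:
- Attack of the fully substituted enol silane on the β-substituted iminium ion may be slow, so protodesilylation could compete.
- Catalyst and substrate facial preferences may be mismatched, with loss of control at C10.
- The Lewis acid stage may isomerise the isopropenyl group.

The fallback sets out from 3 and comes back at 5, which is then closed to 6. The two bonds are made separately. Iridium-catalysed, branched-selective allylic alkylation of fluoride-activated 3 with (E)-crotyl methyl carbonate, using a chiral phosphoramidite chosen for the C10 configuration, would give the 2-(but-3-en-2-yl) ketone F1. Hydroboration–oxidation of its monosubstituted alkene (9-BBN, then NaBO3) would give the primary alcohol F2. Periodinane oxidation of F2 gives 5 as an isolated compound, which is cyclised with BF3·OEt2 in dry CH2Cl2.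

Step 3. The hydride may attack the C12 ketone or add 1,2 to the enone, and the enolate geometry may leak through the s-cis conformer. The fallback sets out from 6 and comes back at 9, relying on thermodynamic rather than kinetic alkene control. Chemoselective Wittig methoxymethylenation of the unhindered acetyl group would give the methyl dienol ether F3. Mild aqueous acid followed by base equilibration would hydrolyse it, with protonation at C8, to the conjugated enal F4, in which the slimmer formyl group should settle syn to the more substituted C6. Chlorite oxidation would give the acid F5, and carbodiimide coupling with N,O-dimethylhydroxylamine gives 9.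

Step 18. The hindered tetrasubstituted amide may react sluggishly, so that ester attack or hydrozirconation of alkenes competes. The fallback sets out from 32 and comes back at 34. The ester is sacrificed and put back. LiAlH4 at −78 → 0 °C would reduce the amide to its stable chelate (aldehyde on work-up) and cleave the decanoate, giving the enal diol F6. The primary C3 hydroxyl of F6 is then acylated selectively over the secondary allylic C16 hydroxyl with 18 and 2,4,6-collidine at −78 °C.

Further compounds
F1 | step 2 | 2-(but-3-en-2-yl)-2-methyl-5-isopropenyl-3-(prop-1-ynyl)cyclohexanone (C6, C10, C11 as in 5) | C1[C@@H](C(C)=C)C[C@H](C#CC)[C@@](C)([C@H](C)C=C)C1=O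
F2 | step 2 | 2-(4-hydroxybutan-2-yl)-2-methyl-5-isopropenyl-3-(prop-1-ynyl)cyclohexanone (C6, C10, C11 as in 5) | C1[C@@H](C(C)=C)C[C@H](C#CC)[C@@](C)([C@H](C)CCO)C1=O
F3 | step 3 | methyl dienol ether of 6 (C2=CH–OMe, E/Z mixture) | C1[C@@H](C(C)=C)C[C@@H]2C(C(C)=COC)=CC[C@@H](C)[C@@]2(C)C1=O
F4 | step 3 | (2Z)-enal corresponding to 9 (CHO syn to C6) | C1[C@@H](C(C)=C)C[C@@H]2/C(=C(/C)C=O)CC[C@@H](C)[C@@]2(C)C1=O
F5 | step 3 | (2Z)-carboxylic acid corresponding to 9 | C1[C@@H](C(C)=C)C[C@@H]2/C(=C(/C)C(=O)O)CC[C@@H](C)[C@@]2(C)C1=O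
F6 | step 18 | 3-O-deacyl target (enal with free C3 and C16 hydroxyls) | OCCC[C@@H]1/C(=C(/C)C=O)CC[C@@H](C)[C@@]1(C)CC/C=C(\C)[C@H](O)C/C=C(\C)CCC=C(C)C
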